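**Plan**
- Retrosynthetic cuts: the three Si–O bonds; the C8–C1″ aryl–allyl bond; the C3–C4 saturation (back to a 2H‑chromene); the C4–C4a bond of the pyran ring; the O1–C2 ether bond; the C2–C3 bond (aldehyde plus ethynyl).
- Forward order: 2,4‑bis(silyloxy)benzaldehyde plus ethynyl Grignard, then the propargylic carbonate, then copper‑catalysed etherification with 2‑bromo‑3‑methoxyphenol (O1–C2), then gold closure of the pyran ring (C4–C4a), then diimide reduction, C8 allylation and desilylation.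
- Enabling feature: C4a lies para to the C7 methoxy group and ortho to O1, so it can attack an alkyne tethered through O1; C8, the other carbon ortho to O1, carries bromine, which blocks it and later becomes the side‑chain handle.
- Stereochemistry: C2 (S) is set by the ligand in the enantioconvergent copper–pybox etherification and is a spectator afterwards. The (E)‑alkene comes from the E‑selective SeO2 oxidation of prenyl chloride and is kept by an SN2 coupling.

Key step: step 5

Remark: 2‑bromo‑3‑methoxyphenol is taken as a purchasable building block, and the (R,R)‑pybox antipode is assumed to give the (S)‑ether; if the sense of induction is the opposite, the mirror‑image ligand is used without other change.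

**Route**

Step 1
Reactants: 1 2,4‑dihydroxybenzaldehyde
Product: 2 2,4‑bis(tert‑butyldimethylsilyloxy)benzaldehyde
Conditions: TBSCl (2.4 equiv), imidazole, DMF, 0 °C → rt
Reagents that add atoms: tert‑butyldimethylsilyl chloride, CC(C)(C)[Si](C)(C)Cl
Why: Imidazole‑mediated silylation of phenols; with excess reagent in DMF the hydrogen‑bonded 2‑OH is silylated as well.

Step 2
Reactants: 2 2,4‑bis(tert‑butyldimethylsilyloxy)benzaldehyde; 3 ethynylmagnesium bromide
Product: 4 rac‑1‑[2,4‑bis(tert‑butyldimethylsilyloxy)phenyl]prop‑2‑yn‑1‑ol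
Conditions: THF, −78 → −20 °C; aq. NH4Cl
Reagents that add atoms: none
Why: Grignard 1,2‑addition to an aryl aldehyde, quenched cold so that the magnesium alkoxide does not take over the ortho silyl group; the carbinol is deliberately racemic because step 4 is enantioconvergent.

Step 3
Reactants: 4 rac‑1‑[2,4‑bis(tert‑butyldimethylsilyloxy)phenyl]prop‑2‑yn‑1‑ol
Product: 5 rac‑tert‑butyl 1‑[2,4‑bis(tert‑butyldimethylsilyloxy)phenyl]prop‑2‑yn‑1‑yl carbonate
Conditions: Boc2O (1.3 equiv), DMAP (10 mol%), CH2Cl2, 0 °C → rt; chromatography on Et3N‑deactivated silica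
Reagents that add atoms: di‑tert‑butyl dicarbonate, CC(C)(C)OC(=O)OC(=O)OC(C)(C)C
Why: DMAP‑catalysed O‑tert‑butoxycarbonylation of a secondary alcohol under non‑acidic conditions; the leaving group later releases only CO2 and the poorly nucleophilic tert‑butanol.

Step 4
Reactants: 5 rac‑tert‑butyl 1‑[2,4‑bis(tert‑butyldimethylsilyloxy)phenyl]prop‑2‑yn‑1‑yl carbonate; 6 2‑bromo‑3‑methoxyphenol
Product: 7 (S)‑2‑bromo‑3‑methoxyphenyl 1‑[2,4‑bis(tert‑butyldimethylsilyloxy)phenyl]prop‑2‑yn‑1‑yl ether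
Conditions: Cu(OTf)·½C6H6 (5 mol%), (R,R)‑Ph‑pybox (10 mol%), i‑Pr2NEt (1.2 equiv), CH2Cl2, −20 °C
Reagents that add atoms: none
Why: Copper‑catalysed asymmetric propargylic etherification with a phenol: both enantiomers of 5 lose the carbonate to give the same copper allenylidene, and the pybox ligand directs the phenoxide to one face of its γ‑carbon, which sets C2 as (S).

Step 5
Reactants: 7 (S)‑2‑bromo‑3‑methoxyphenyl 1‑[2,4‑bis(tert‑butyldimethylsilyloxy)phenyl]prop‑2‑yn‑1‑yl ether
Product: 8 (S)‑8‑bromo‑2‑[2,4‑bis(tert‑butyldimethylsilyloxy)phenyl]‑7‑methoxy‑2H‑chromene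
Conditions: [JohnPhosAu(NCMe)]SbF6 (3 mol%), CH2Cl2, 0 °C → rt, dark
Reagents that add atoms: none
Why: The cationic phosphine–gold(I) fragment binds the terminal alkyne of 7 as a π‑acid, and the arene carbon para to the methoxy group (the future C4a) attacks the distal alkyne carbon in an intramolecular Friedel–Crafts reaction; rearomatisation and protodeauration of the vinyl–gold species release the 2H‑chromene and the catalyst. This is the established gold(I)‑catalysed intramolecular hydroarylation of aryl propargyl ethers to 2H‑chromenes. The pyran ring closes in the 6‑endo‑dig mode, with C4–C4a as the only new skeletal bond. No stereocentre is created: C2, set in step 4, lies outside the bond‑forming events and is carried over unchanged as long as its C–O bond is not ionised. The selectivity needed is 6‑endo attack at C4a rather than 5‑exo closure, attack at the other ortho carbon or heterolysis of the benzylic, propargylic ether; the para methoxy group directs the attack to C4a, the bromine blocks C8, the terminal alkyne favours the endo mode, and the soft, weakly oxophilic catalyst at low temperature together with the attenuated donor strength of the silyloxy groups should keep the C2–O1 bond intact.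

Step 6
Reactants: 8 (S)‑8‑bromo‑2‑[2,4‑bis(tert‑butyldimethylsilyloxy)phenyl]‑7‑methoxy‑2H‑chromene
Product: 9 (S)‑8‑bromo‑2‑[2,4‑bis(tert‑butyldimethylsilyloxy)phenyl]‑7‑methoxychroman
Conditions: 2‑nitrobenzenesulfonyl hydrazide (NBSH, excess, in portions), Et3N, CH2Cl2, rt
Reagents that add atoms: none
Why: Diimide reduction: concerted syn transfer of H2 to the cis‑disubstituted styrenic C3=C4 bond, which leaves the aryl bromide, the benzylic C2–O bond and the silyl ethers untouched (all at risk under Pd/H2) and does not involve C2.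

Step 7
Reactants: 10 prenyl chloride (1‑chloro‑3‑methylbut‑2‑ene)
Product: 11 (E)‑4‑chloro‑2‑methylbut‑2‑en‑1‑ol
Conditions: SeO2 (cat.), t‑BuOOH, CH2Cl2, rt
Reagents that add atoms: selenium dioxide, O=[Se]=O (catalytic oxygen carrier); tert‑butyl hydroperoxide, CC(C)(C)OO (terminal oxidant)
Why: Sharpless catalytic SeO2 allylic oxidation (ene reaction, then [2,3]‑sigmatropic shift), which oxidises the (E)‑methyl group of a trisubstituted alkene and so fixes the (E)‑geometry of the side chain.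

Step 8
Reactants: 11 (E)‑4‑chloro‑2‑methylbut‑2‑en‑1‑ol
Product: 12 (E)‑tert‑butyl[(4‑chloro‑2‑methylbut‑2‑en‑1‑yl)oxy]dimethylsilane
Conditions: TBSCl, imidazole, CH2Cl2, 0 °C → rt
Reagents that add atoms: tert‑butyldimethylsilyl chloride, CC(C)(C)[Si](C)(C)Cl
Why: Standard silylation of a primary alcohol, which masks the hydroxyl against the organometallic reagent of step 9.

Step 9
Reactants: 9 (S)‑8‑bromo‑2‑[2,4‑bis(tert‑butyldimethylsilyloxy)phenyl]‑7‑methoxychroman; 12 (E)‑tert‑butyl[(4‑chloro‑2‑methylbut‑2‑en‑1‑yl)oxy]dimethylsilane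
Product: 15 (S)‑2‑[2,4‑bis(tert‑butyldimethylsilyloxy)phenyl]‑8‑[(E)‑4‑(tert‑butyldimethylsilyloxy)‑3‑methylbut‑2‑en‑1‑yl]‑7‑methoxychroman, via C8 aryllithium 13 (not isolated), via C8 arylcopper 14 (not isolated)
Conditions: n‑BuLi (1.05 equiv), THF, −78 °C; CuBr·SMe2 (1.1 equiv), −78 → −40 °C; 12 (1.5 equiv), −40 → 0 °C
Reagents that add atoms: none
Why: Bromine–lithium exchange and transmetalation to copper give a soft aryl nucleophile that displaces the primary allylic chloride by SN2 (copper‑mediated allylic substitution, as in the prenylation of 2,6‑dioxygenated aryl metals); the SN2′ mode would have to build a quaternary carbon next to a di‑ortho‑substituted arene, and the alkene geometry is not touched.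

Step 10
Reactants: 15 (S)‑2‑[2,4‑bis(tert‑butyldimethylsilyloxy)phenyl]‑8‑[(E)‑4‑(tert‑butyldimethylsilyloxy)‑3‑methylbut‑2‑en‑1‑yl]‑7‑methoxychroman
Product: 16 morusyunnansin E, (S)‑4‑{8‑[(E)‑4‑hydroxy‑3‑methylbut‑2‑en‑1‑yl]‑7‑methoxychroman‑2‑yl}benzene‑1,3‑diol
Conditions: TBAF/AcOH (1:1, 5 equiv), THF, 0 °C → rt
Reagents that add atoms: none
Why: Fluoride‑mediated cleavage of the two aryl and one primary alkyl Si–O bonds; the acetic acid buffer keeps the freed 2′‑phenol protonated, so the benzylic C2–O1 bond should not open through an ortho‑quinone methide and C2 should keep its configuration.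

**Compound list**
1 | 2,4‑dihydroxybenzaldehyde | O=Cc1ccc(O)cc1O | starting material
2 | 2,4‑bis(tert‑butyldimethylsilyloxy)benzaldehyde | O=Cc1ccc(O[Si](C)(C)C(C)(C)C)cc1O[Si](C)(C)C(C)(C)C | intermediate
3 | ethynylmagnesium bromide | C#C[Mg]Br | starting material
4 | rac‑1‑[2,4‑bis(tert‑butyldimethylsilyloxy)phenyl]prop‑2‑yn‑1‑ol | C#CC(O)c1ccc(O[Si](C)(C)C(C)(C)C)cc1O[Si](C)(C)C(C)(C)C | intermediate
5 | rac‑tert‑butyl 1‑[2,4‑bis(tert‑butyldimethylsilyloxy)phenyl]prop‑2‑yn‑1‑yl carbonate | C#CC(OC(=O)OC(C)(C)C)c1ccc(O[Si](C)(C)C(C)(C)C)cc1O[Si](C)(C)C(C)(C)C | intermediate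
6 | 2‑bromo‑3‑methoxyphenol | COc1cccc(O)c1Br | starting material
7 | (S)‑2‑bromo‑3‑methoxyphenyl 1‑[2,4‑bis(tert‑butyldimethylsilyloxy)phenyl]prop‑2‑yn‑1‑yl ether | COc1cccc(O[C@H](c2ccc(O[Si](C)(C)C(C)(C)C)cc2O[Si](C)(C)C(C)(C)C)C#C)c1Br | intermediate
8 | (S)‑8‑bromo‑2‑[2,4‑bis(tert‑butyldimethylsilyloxy)phenyl]‑7‑methoxy‑2H‑chromene | COc1ccc2c(c1Br)O[C@H](c1ccc(O[Si](C)(C)C(C)(C)C)cc1O[Si](C)(C)C(C)(C)C)C=C2 | intermediate
9 | (S)‑8‑bromo‑2‑[2,4‑bis(tert‑butyldimethylsilyloxy)phenyl]‑7‑methoxychroman | COc1ccc2c(c1Br)O[C@H](c1ccc(O[Si](C)(C)C(C)(C)C)cc1O[Si](C)(C)C(C)(C)C)CC2 | intermediate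
10 | prenyl chloride (1‑chloro‑3‑methylbut‑2‑ene) | CC(C)=CCCl | starting material
11 | (E)‑4‑chloro‑2‑methylbut‑2‑en‑1‑ol | OC/C(C)=C/CCl | intermediate
12 | (E)‑tert‑butyl[(4‑chloro‑2‑methylbut‑2‑en‑1‑yl)oxy]dimethylsilane | CC(C)(C)[Si](C)(C)OC/C(C)=C/CCl | intermediate
13 | [(S)‑2‑[2,4‑bis(tert‑butyldimethylsilyloxy)phenyl]‑7‑methoxychroman‑8‑yl]lithium | COc1ccc2c(c1[Li])O[C@H](c1ccc(O[Si](C)(C)C(C)(C)C)cc1O[Si](C)(C)C(C)(C)C)CC2 | intermediate
14 | [(S)‑2‑[2,4‑bis(tert‑butyldimethylsilyloxy)phenyl]‑7‑methoxychroman‑8‑yl]copper | COc1ccc2c(c1[Cu])O[C@H](c1ccc(O[Si](C)(C)C(C)(C)C)cc1O[Si](C)(C)C(C)(C)C)CC2 | intermediate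
15 | (S)‑2‑[2,4‑bis(tert‑butyldimethylsilyloxy)phenyl]‑8‑[(E)‑4‑(tert‑butyldimethylsilyloxy)‑3‑methylbut‑2‑en‑1‑yl]‑7‑methoxychroman | COc1ccc2c(c1C/C=C(\C)CO[Si](C)(C)C(C)(C)C)O[C@H](c1ccc(O[Si](C)(C)C(C)(C)C)cc1O[Si](C)(C)C(C)(C)C)CC2 | intermediate
16 | morusyunnansin E, (S)‑4‑{8‑[(E)‑4‑hydroxy‑3‑methylbut‑2‑en‑1‑yl]‑7‑methoxychroman‑2‑yl}benzene‑1,3‑diol | COc1ccc2c(c1C/C=C(\C)CO)O[C@H](c1ccc(O)cc1O)CC2 | target

**Step count and risks**

Total step count: 10 (steps 1–6, 9 and 10 in the main line; steps 7 and 8 for the side‑chain reagent).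
Longest linear sequence: 8 steps (1 → 2 → 4 → 5 → 7 → 8 → 9 → 15 → 16).

Steps most likely to fail:

1. Step 4. The carbonate may ionise without copper, since the cation would be benzylic, propargylic and flanked by two oxygen donors. A racemic background substitution, or attack through a ring carbon of the phenol, would then erode the enantiomeric purity at C2. The fallback sets out from aldehyde 2 and comes back at ether 7; it sets the centre by reagent‑controlled alkynylation and transfers it with inversion. Zinc‑acetylide addition of trimethylsilylacetylene to 2 (Me2Zn, ProPhenol ligand of the antipode that delivers this enantiomer, toluene) should give (S)‑1‑[2,4‑bis(tert‑butyldimethylsilyloxy)phenyl]‑3‑(trimethylsilyl)prop‑2‑yn‑1‑ol F1. Its descriptor differs from that of the next compound only because the silylalkynyl group outranks the aryl group. Silver‑catalysed protodesilylation of the alkyne (AgNO3 cat., acetone/H2O), which spares aryl silyl ethers, should give (R)‑1‑[2,4‑bis(tert‑butyldimethylsilyloxy)phenyl]prop‑2‑yn‑1‑ol F2. Mitsunobu etherification of F2 with phenol 6 (PPh3, DIAD, toluene, 0 °C) proceeds with SN2 inversion and should return 7.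

2. Step 5. Heterolysis of the C2–O1 bond under the cationic catalyst or adventitious acid would racemise C2 or release phenol 6, and 5‑exo closure could compete. The fallback sets out from 7 and comes back at chroman 9; it lowers the donor strength of the resorcinol ring before the ring closure. Fluoride‑triggered silyl‑to‑acetyl exchange (CsF, Ac2O, DMF, 0 °C) should give (S)‑4‑[1‑(2‑bromo‑3‑methoxyphenoxy)prop‑2‑yn‑1‑yl]‑1,3‑phenylene diacetate F3, in which the benzylic cation is far less stabilised. The same gold hydroarylation should give (S)‑4‑(8‑bromo‑7‑methoxy‑2H‑chromen‑2‑yl)‑1,3‑phenylene diacetate F4, and diimide reduction should give (S)‑4‑(8‑bromo‑7‑methoxychroman‑2‑yl)‑1,3‑phenylene diacetate F5. Methanolysis (K2CO3 cat., MeOH, 0 °C) should give (S)‑4‑(8‑bromo‑7‑methoxychroman‑2‑yl)benzene‑1,3‑diol F6, and silylation (TBSCl, imidazole, DMF) returns 9.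

3. Step 9. Proton transfer from C2–H to the C8 aryllithium before transmetalation, delivery in the SN2′ mode, or slow coupling of the hindered arylcopper with the allylic chloride would each cost material or stereochemical integrity. The fallback sets out from 9 and comes back at target 16; it avoids organolithium chemistry and builds the alkene by metathesis. Fluoride‑free Stille coupling of 9 with allyltributylstannane (Pd(Pt‑Bu3)2 cat., toluene, 90 °C) should give (S)‑8‑allyl‑2‑[2,4‑bis(tert‑butyldimethylsilyloxy)phenyl]‑7‑methoxychroman F7. E‑selective cross‑metathesis with methacrolein (Grubbs II, CH2Cl2, 40 °C) should give (S,E)‑4‑{2‑[2,4‑bis(tert‑butyldimethylsilyloxy)phenyl]‑7‑methoxychroman‑8‑yl}‑2‑methylbut‑2‑enal F8. Luche reduction (NaBH4, CeCl3·7H2O, MeOH, 0 °C) should give (S,E)‑4‑{2‑[2,4‑bis(tert‑butyldimethylsilyloxy)phenyl]‑7‑methoxychroman‑8‑yl}‑2‑methylbut‑2‑en‑1‑ol F9, and buffered desilylation as in step 10 gives 16.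

**Further compounds**
F1 | step 4 | (S)‑1‑[2,4‑bis(tert‑butyldimethylsilyloxy)phenyl]‑3‑(trimethylsilyl)prop‑2‑yn‑1‑ol | O[C@@H](c1ccc(O[Si](C)(C)C(C)(C)C)cc1O[Si](C)(C)C(C)(C)C)C#C[Si](C)(C)C
F2 | step 4 | (R)‑1‑[2,4‑bis(tert‑butyldimethylsilyloxy)phenyl]prop‑2‑yn‑1‑ol | O[C@@H](c1ccc(O[Si](C)(C)C(C)(C)C)cc1O[Si](C)(C)C(C)(C)C)C#C
F3 | step 5 | (S)‑4‑[1‑(2‑bromo‑3‑methoxyphenoxy)prop‑2‑yn‑1‑yl]‑1,3‑phenylene diacetate | COc1cccc(O[C@H](c2ccc(OC(C)=O)cc2OC(C)=O)C#C)c1Br
F4 | step 5 | (S)‑4‑(8‑bromo‑7‑methoxy‑2H‑chromen‑2‑yl)‑1,3‑phenylene diacetate | COc1ccc2c(c1Br)O[C@H](c1ccc(OC(C)=O)cc1OC(C)=O)C=C2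
F5 | step 5 | (S)‑4‑(8‑bromo‑7‑methoxychroman‑2‑yl)‑1,3‑phenylene diacetate | COc1ccc2c(c1Br)O[C@H](c1ccc(OC(C)=O)cc1OC(C)=O)CC2
F6 | step 5 | (S)‑4‑(8‑bromo‑7‑methoxychroman‑2‑yl)benzene‑1,3‑diol | COc1ccc2c(c1Br)O[C@H](c1ccc(O)cc1O)CC2
F7 | step 9 | (S)‑8‑allyl‑2‑[2,4‑bis(tert‑butyldimethylsilyloxy)phenyl]‑7‑methoxychroman | COc1ccc2c(c1CC=C)O[C@H](c1ccc(O[Si](C)(C)C(C)(C)C)cc1O[Si](C)(C)C(C)(C)C)CC2
F8 | step 9 | (S,E)‑4‑{2‑[2,4‑bis(tert‑butyldimethylsilyloxy)phenyl]‑7‑methoxychroman‑8‑yl}‑2‑methylbut‑2‑enal | COc1ccc2c(c1C/C=C(\C)C=O)O[C@H](c1ccc(O[Si](C)(C)C(C)(C)C)cc1O[Si](C)(C)C(C)(C)C)CC2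
F9 | step 9 | (S,E)‑4‑{2‑[2,4‑bis(tert‑butyldimethylsilyloxy)phenyl]‑7‑methoxychroman‑8‑yl}‑2‑methylbut‑2‑en‑1‑ol | COc1ccc2c(c1C/C=C(\C)CO)O[C@H](c1ccc(O[Si](C)(C)C(C)(C)C)cc1O[Si](C)(C)C(C)(C)C)CC2
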